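Follow the substrate.

| flask | substrate | free catalyst | time |
|---|---|---|---|
| ochre | 0.600 M | 0.0120 M |  |
| blue | 0.240 M | 0.0120 M |  |
| red | 0.900 M | 0.0120 M |  |
| grey | 0.600 M | 0.00600 M |  |
| amber | 0.600 M | 0.0120 M | 90 min |

- ochre run (time / min: [target] / M): 1.2: 0.0247; 1.9: 0.0466; 3.0: 0.0612; 4.8: 0.0858; 7.6: 0.1114; 12: 0.1357; 19: 0.1589; 30: 0.1619
- blue run (time / min: [target] / M): 1.2: 0.0156; 1.9: 0.0224; 3.0: 0.0330; 4.8: 0.0438; 7.6: 0.0622; 12: 0.0798; 19: 0.0969; 30: 0.1061
- red run (time / min: [target] / M): 1.2: 0.0394; 1.9: 0.0547; 3.0: 0.0785; 4.8: 0.1086; 7.6: 0.1373; 12: 0.1669; 19: 0.1804; 30: 0.1946
- grey run (time / min: [target] / M): 1.2: 0.0087; 1.9: 0.0079; 3.0: 0.0149; 4.8: 0.0235; 7.6: 0.0310; 12: 0.0445; 19: 0.0518; 30: 0.0590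

(scatter of a reading: 0.002 M)

- the power of [substrate] that the first rate follows, about the charge of the ochre run; measure it at two percent of substrate made into target (one fixed amount of target, the same in the runs compared)
- the power of [free catalyst] that the first rate follows, about the charge of the ochre run; measure it at two percent of substrate made into target
- target in the amber run at 90 min, as a share of the substrate charged

- Overall: substrate -> target, with free catalyst as catalyst.
- Constant volume, constant temperature.
- A reading of a species includes what of it is bound.
- An order is taken over about fifteen percent of the charge, up and down.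

We keep the books of the ochre run as shares of its charge, entered from the target readings. By 4.8 min target holds 14.3% of the charge. By 12 min it has gained a further 8.32%, by 19 min another 3.87%, and by 30 min just 0.500%, which is close to the scatter of one reading, 0.333% of the charge. At the last reading the ochre books stand near 27.0%, and the readings do not say where the other 73.0% stands.

We solve the run at both ends and join them. The late end gives a ceiling, the early end the pace of approach. We call that pace the stopping time, read from the ochre run as 6.36 min: the time in which the gap between target and its ceiling shrinks by a factor e, reckoned here from the gap at the start and the gap at 4.8 min, with the reading at 30 min standing in for the ceiling. At 30 min the ochre gap is then reckoned at 0.894% of the ceiling, so we estimate the ceiling at 27.2% of the charge. The amber run repeats the ochre charge, and 90 min is 14.2 stopping times, so we commit to that share for amber.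

The forecast gives 0.79 (0.6 to 0.95) for the substrate order, 1.9 (1.5 to 2.2) for the catalyst order, and 28.5% (26.5% to 32%) for amber, higher than our share, “allowing a small tail”.

The flask gives 0.80 for the substrate order, 2.1 for the catalyst order and 28.6% for amber, which is 1.4 percentage points above our share.

    free catalyst + substrate ⇌ catalyst-substrate complex, settled at all times (0.2110 M⁻¹)
    catalyst-substrate complex + free catalyst → target + 2 free catalyst (1842 M⁻¹ min⁻¹)
    free catalyst + target → spent catalyst + target (0.2406 M⁻¹ min⁻¹)
    2 substrate → homo dimer (0.1668 M⁻¹ min⁻¹)

Without the conversion of two substrate into homo dimer, target in the amber run comes to 48.5% instead of 28.6%. The stopping time also gives the passage to a quarter of the charge: 16.6 min for the ochre run, where the flask takes 16.0 min. Read the same way, the blue run has a stopping time of 9.02 min, which puts a quarter of its own charge at 7.51 min, and the flask takes 7.30 min.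

The earlier runs and the new flask come from a simulation from invented constants; scatter was added.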